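Ring B (C1'–C6') is cut away from C2. The 5-methoxy-1,4-benzoquinone, with para oxygens at C2' and C5', a methoxy at C4' and its attachment to C2 through C1', is the oxidised form of a para-methoxyphenol that a Dötz benzannulation can assemble. In one operation a terminal alkyne on C2, a methoxy(1-methoxyvinyl)carbene ligand on zerovalent chromium and one CO form C5'–C6', C1'–C2' and C2'–C3' and close ring B with every oxygen in place. The precursor is the (2S)-2-ethynylchroman-4-one carrying the finished ring A (5-OBn, 6,8-dimethyl, 7-OMe), its stereocentre set beforehand by copper-catalysed asymmetric alkynylation of the chromone.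

Key step: step 8

Remark on numbering: flavanone locants are used (O1, C2, C3, C4, C4a, C5–C8, C8a; ring A is the benzo ring, ring C the pyranone, ring B is C1'–C6'). Acetophenones are named as phenylethanones so that primed locants always mean ring B.

Assumption: the sense of induction in step 5 is fixed by the ligand antipode; the enantiomer of the bis(oxazoline) that delivers the (2S) product is used, and the configuration is to be confirmed at compound 11.

Step 1
Reactants: 1 1-(2,4,6-trihydroxyphenyl)ethan-1-one (phloroacetophenone)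
Product: 2 1-(2,4,6-trihydroxy-3,5-dimethylphenyl)ethan-1-one
Conditions: MeI (2.1 equiv), NaOMe, MeOH, 0 °C to reflux
Reagents that add atoms: iodomethane, CI
Why: The phloroglucinol phenoxide reacts as a vinylogous enolate at its two free ring carbons, so two equivalents of MeI should install both C-methyl groups (C-alkylation of a phloroacetophenone), and limiting the MeI restrains a dearomatising third methylation.

Step 2
Reactants: 2 1-(2,4,6-trihydroxy-3,5-dimethylphenyl)ethan-1-one
Product: 3 1-(2,6-dihydroxy-4-methoxy-3,5-dimethylphenyl)ethan-1-one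
Conditions: Me2SO4 (1.0 equiv), K2CO3, acetone, rt to 50 °C
Reagents that add atoms: dimethyl sulfate, COS(=O)(=O)OC
Why: The hydroxyl para to the acetyl group is the most acidic and takes no part in hydrogen bonding to the carbonyl, so one equivalent of Me2SO4 should etherify it first (Williamson ether synthesis).

Step 3
Reactants: 3 1-(2,6-dihydroxy-4-methoxy-3,5-dimethylphenyl)ethan-1-one
Product: 4 1-[2-(benzyloxy)-6-hydroxy-4-methoxy-3,5-dimethylphenyl]ethan-1-one
Conditions: BnBr (1.1 equiv), K2CO3, DMF, rt to 50 °C
Reagents that add atoms: benzyl bromide, BrCc1ccccc1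
Why: The two ortho hydroxyls are equivalent, and after the first Williamson benzylation the remaining one becomes the sole, strong hydrogen-bond donor to the carbonyl and should resist a second alkylation.

Step 4
Reactants: 4 1-[2-(benzyloxy)-6-hydroxy-4-methoxy-3,5-dimethylphenyl]ethan-1-one
Product: 6 5-(benzyloxy)-7-methoxy-6,8-dimethyl-4H-chromen-4-one, via enaminone 5 (not isolated)
Conditions: Me2NCH(OMe)2, toluene, 100 °C; concentrate; then conc. HCl, CH2Cl2, 40 °C
Reagents that add atoms: N,N-dimethylformamide dimethyl acetal, COC(OC)N(C)C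
Why: Condensation of the methyl ketone with the formamide acetal gives the enaminone, and acid then drives addition of the free phenol to its β-carbon with loss of dimethylamine (enaminone route to chromones), which the benzyl ether tolerates.

Step 5
Reactants: 6 5-(benzyloxy)-7-methoxy-6,8-dimethyl-4H-chromen-4-one; 7 trimethylsilylacetylene
Product: 10 (2S)-5-(benzyloxy)-7-methoxy-6,8-dimethyl-2-[(trimethylsilyl)ethynyl]chroman-4-one, via silyloxybenzopyrylium triflate 8 (not isolated), via silyl enol ether 9 (not isolated)
Conditions: TBSOTf (1.3 equiv), CH2Cl2, rt; then CuI (10 mol%), Ph-BOX ligand [2,2'-(propane-2,2-diyl)bis(4-phenyl-4,5-dihydrooxazole), 12 mol%], 7 (2 equiv), iPr2NEt, toluene/CH2Cl2, −78 to −40 °C; then 3 M HCl, THF, 0 °C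
Reagents that add atoms: none
Why: O-Silylation of the C4 carbonyl turns the chromone into a planar 4-silyloxybenzopyrylium ion, the ligand-bound acetylide of monovalent copper adds to C2 from one face and so sets C2 as S, and acid hydrolyses the silyl enol ether (copper-catalysed enantioselective alkynylation of chromones through benzopyrylium ions).

Step 6
Reactants: 10 (2S)-5-(benzyloxy)-7-methoxy-6,8-dimethyl-2-[(trimethylsilyl)ethynyl]chroman-4-one
Product: 11 (2S)-5-(benzyloxy)-2-ethynyl-7-methoxy-6,8-dimethylchroman-4-one
Conditions: AgNO3 (10 mol%), MeOH/H2O/CH2Cl2, rt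
Reagents that add atoms: none
Why: Silver-catalysed protiodesilylation of the alkynylsilane runs through the silver acetylide under neutral conditions, so the base-sensitive C2 centre (retro-oxa-Michael opening of ring C) should not be put at risk.

Step 7
Reactants: 12 methyl vinyl ether; 13 chromium hexacarbonyl Cr(CO)6
Product: 16 pentacarbonyl[methoxy(1-methoxyvinyl)carbene]chromium, via 1-methoxyvinyllithium 14 (not isolated), via lithium acylchromate 15 (not isolated)
Conditions: t-BuLi, THF, −78 to 0 °C; then 13, Et2O/THF, 0 °C to rt; evaporate; then Me3OBF4, CH2Cl2, 0 °C, Ar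
Reagents that add atoms: trimethyloxonium tetrafluoroborate, C[O+](C)C.F[B-](F)(F)F
Why: tert-Butyllithium removes the α-vinyl proton of the enol ether, the vinyllithium adds to a CO ligand of Cr(CO)6 and the acylchromate oxygen is methylated by the oxonium salt (Fischer carbene synthesis).

Step 8
Reactants: 11 (2S)-5-(benzyloxy)-2-ethynyl-7-methoxy-6,8-dimethylchroman-4-one; 16 pentacarbonyl[methoxy(1-methoxyvinyl)carbene]chromium
Product: 18 (2S)-5-(benzyloxy)-2-(2-hydroxy-4,5-dimethoxyphenyl)-7-methoxy-6,8-dimethylchroman-4-one, via tricarbonylchromium arene complex 17 (not isolated)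
Conditions: 16 (1.5 equiv), slow addition of 11, degassed THF, 50 °C, Ar; then air, EtOAc, rt
Reagents that add atoms: none
Why: Thermal loss of one CO from 16 lets the alkyne of 11 coordinate and insert into the Cr=C bond (C5'–C6'), CO insertion turns the vinylcarbene into a chromium-bound dienylketene (C1'–C2'), and ring closure onto the vinyl CH2 (C2'–C3') followed by enolisation gives the phenol as its Cr(CO)3 complex 17, from which air removes the metal. This is the Dötz benzannulation of an alkenyl(alkoxy)carbene complex of zerovalent chromium with a terminal alkyne; carbene ligands made from α-lithiated enol ethers are the closest relatives of 16. Ring B closes by thermal 6π electrocyclisation of the metal-bound dienylketene. No stereocentre is formed, and the propargylic C2 centre is a bystander because the neutral conditions trigger neither enolisation at C3 nor opening of the C2–O1 bond. The step needs regioselective insertion with the unsubstituted alkyne carbon bonded to the carbene carbon, and the steric difference between H and the branched C2 substituent secures it, so the chromanone ends up ortho to the new hydroxyl and para to the C4' methoxy. Phenol formation rather than CO-free five-membered ring closure is favoured by the alkenyl carbene ligand, the alkoxy donor and the ethereal solvent, and the C4 ketone and the ethers should be inert.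

Step 9
Reactants: 18 (2S)-5-(benzyloxy)-2-(2-hydroxy-4,5-dimethoxyphenyl)-7-methoxy-6,8-dimethylchroman-4-one
Product: 19 (2S)-5-(benzyloxy)-7-methoxy-2-(4-methoxy-3,6-dioxocyclohexa-1,4-dien-1-yl)-6,8-dimethylchroman-4-one
Conditions: PhI(OAc)2 (1.1 equiv), MeCN/H2O, 0 °C
Reagents that add atoms: water, O
Why: The only free phenol is activated on trivalent iodine, water adds at C5' para to it and methanol is expelled to give the quinone (oxidative demethylation of a hydroquinone monomethyl ether), while the benzyl ether, the fully substituted ring A and C2 should stay untouched.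

Step 10
Reactants: 19 (2S)-5-(benzyloxy)-7-methoxy-2-(4-methoxy-3,6-dioxocyclohexa-1,4-dien-1-yl)-6,8-dimethylchroman-4-one
Product: 21 (2S)-5-hydroxy-7-methoxy-2-(4-methoxy-3,6-dioxocyclohexa-1,4-dien-1-yl)-6,8-dimethylchroman-4-one (target), via hydroquinone 20 (not isolated)
Conditions: H2 (1 atm), Pd/C, EtOAc, rt; filter; then air, EtOAc, rt
Reagents that add atoms: none
Why: Hydrogenolysis over Pd/C cleaves the benzyl ether while the quinone is held as its hydroquinone, which air should reoxidise to the methoxyquinone (benzyl ether hydrogenolysis followed by autoxidation), and the freed 5-OH is stabilised by its hydrogen bond to C4=O.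

Compound list
1 | 1-(2,4,6-trihydroxyphenyl)ethan-1-one (phloroacetophenone) | CC(=O)c1c(O)cc(O)cc1O | starting material
2 | 1-(2,4,6-trihydroxy-3,5-dimethylphenyl)ethan-1-one | CC(=O)c1c(O)c(C)c(O)c(C)c1O | intermediate
3 | 1-(2,6-dihydroxy-4-methoxy-3,5-dimethylphenyl)ethan-1-one | CC(=O)c1c(O)c(C)c(OC)c(C)c1O | intermediate
4 | 1-[2-(benzyloxy)-6-hydroxy-4-methoxy-3,5-dimethylphenyl]ethan-1-one | CC(=O)c1c(O)c(C)c(OC)c(C)c1OCc1ccccc1 | intermediate
5 | (E)-1-[2-(benzyloxy)-6-hydroxy-4-methoxy-3,5-dimethylphenyl]-3-(dimethylamino)prop-2-en-1-one | CN(C)/C=C/C(=O)c1c(O)c(C)c(OC)c(C)c1OCc1ccccc1 | intermediate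
6 | 5-(benzyloxy)-7-methoxy-6,8-dimethyl-4H-chromen-4-one | O=c1ccoc2c(C)c(OC)c(C)c(OCc3ccccc3)c12 | intermediate
7 | trimethylsilylacetylene | C#C[Si](C)(C)C | starting material
8 | 5-(benzyloxy)-4-[(tert-butyldimethylsilyl)oxy]-7-methoxy-6,8-dimethylchromenylium trifluoromethanesulfonate | CC(C)(C)[Si](C)(C)Oc1cc[o+]c2c(C)c(OC)c(C)c(OCc3ccccc3)c12.[O-]S(=O)(=O)C(F)(F)F | intermediate
9 | {[(2S)-5-(benzyloxy)-7-methoxy-6,8-dimethyl-2-[(trimethylsilyl)ethynyl]-2H-chromen-4-yl]oxy}(tert-butyl)dimethylsilane | C[Si](C)(C)C#C[C@@H]1C=C(O[Si](C)(C)C(C)(C)C)c2c(OCc3ccccc3)c(C)c(OC)c(C)c2O1 | intermediate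
10 | (2S)-5-(benzyloxy)-7-methoxy-6,8-dimethyl-2-[(trimethylsilyl)ethynyl]chroman-4-one | C[Si](C)(C)C#C[C@@H]1CC(=O)c2c(OCc3ccccc3)c(C)c(OC)c(C)c2O1 | intermediate
11 | (2S)-5-(benzyloxy)-2-ethynyl-7-methoxy-6,8-dimethylchroman-4-one | C#C[C@@H]1CC(=O)c2c(OCc3ccccc3)c(C)c(OC)c(C)c2O1 | intermediate
12 | methyl vinyl ether | COC=C | starting material
13 | chromium hexacarbonyl Cr(CO)6 | O=C=[Cr](=C=O)(=C=O)(=C=O)(=C=O)=C=O | starting material
14 | 1-methoxyvinyllithium | [Li]C(=C)OC | intermediate
15 | lithium pentacarbonyl(2-methoxyacryloyl)chromate | COC(=C)C(O[Li])=[Cr](=C=O)(=C=O)(=C=O)(=C=O)=C=O | intermediate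
16 | pentacarbonyl[methoxy(1-methoxyvinyl)carbene]chromium | COC(=C)C(OC)=[Cr](=C=O)(=C=O)(=C=O)(=C=O)=C=O | intermediate
17 | tricarbonylchromium complex of 18, metal η6-bound to ring B (hapticity not expressible, fragment written after a dot) | COc1cc(O)c(cc1OC)[C@@H]1CC(=O)c2c(OCc3ccccc3)c(C)c(OC)c(C)c2O1.O=C=[Cr](=C=O)=C=O | intermediate
18 | (2S)-5-(benzyloxy)-2-(2-hydroxy-4,5-dimethoxyphenyl)-7-methoxy-6,8-dimethylchroman-4-one | COc1cc(O)c(cc1OC)[C@@H]1CC(=O)c2c(OCc3ccccc3)c(C)c(OC)c(C)c2O1 | intermediate
19 | (2S)-5-(benzyloxy)-7-methoxy-2-(4-methoxy-3,6-dioxocyclohexa-1,4-dien-1-yl)-6,8-dimethylchroman-4-one | COC1=CC(=O)C([C@@H]2CC(=O)c3c(OCc4ccccc4)c(C)c(OC)c(C)c3O2)=CC1=O | intermediate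
20 | (2S)-2-(2,5-dihydroxy-4-methoxyphenyl)-5-hydroxy-7-methoxy-6,8-dimethylchroman-4-one | COc1cc(O)c(cc1O)[C@@H]1CC(=O)c2c(O)c(C)c(OC)c(C)c2O1 | intermediate
21 | (2S)-5-hydroxy-7-methoxy-2-(4-methoxy-3,6-dioxocyclohexa-1,4-dien-1-yl)-6,8-dimethylchroman-4-one | COC1=CC(=O)C([C@@H]2CC(=O)c3c(O)c(C)c(OC)c(C)c3O2)=CC1=O | target

Total step count: 10. Longest linear sequence: 9 (steps 1 to 6, then 8, 9 and 10); step 7 is a one-step side branch.

Steps most likely to fail

Step 8. The α-methoxyvinyl carbene complex may decompose before insertion. The chromium vinylcarbene intermediate may also be diverted into CO-free cyclisation or alkyne oligomerisation, so that the phenol pathway is lost. The fallback gives up the benzannulation and brings ring B in whole. It sets out from chromone 6: palladium-catalysed asymmetric conjugate addition of commercial (2,4,5-trimethoxyphenyl)boronic acid [Pd(OCOCF3)2, tert-butyl pyridine-oxazoline ligand of the antipode giving 2S, NH4PF6, H2O, ClCH2CH2Cl, 60 °C] should give (2S)-5-(benzyloxy)-7-methoxy-6,8-dimethyl-2-(2,4,5-trimethoxyphenyl)chroman-4-one F1. Oxidative demethylation of its para-dimethoxy pair (C2'/C5') with (NH4)2Ce(NO3)6 in MeCN/H2O at 0 °C should then give the quinone, and the route is rejoined at 19.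

Step 5. Facial discrimination may be poor, or addition to the crowded benzopyrylium ion may be slow, because the peri 5-benzyloxy group sits next to the silyloxy group; the result would be low enantiomeric purity or low conversion. The fallback replaces asymmetric catalysis by resolution. It sets out from 6: the same silyl-triflate-mediated copper alkynylation without chiral ligand (TBSOTf, CuI, iPr2NEt, 7; acid work-up) should give racemic 5-(benzyloxy)-7-methoxy-6,8-dimethyl-2-[(trimethylsilyl)ethynyl]chroman-4-one F2. Its enantiomers are separated by preparative chromatography on a chiral stationary phase, and the (2S) fraction rejoins the route at 10.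

Step 10. Debenzylation may be incomplete, the benzylic C2–O1 bond may be cleaved reductively while ring B is a hydroquinone, or aerial reoxidation may be incomplete. The fallback avoids hydrogen in the presence of the quinone and moves the oxidation to the end. It sets out from 18: chelation-assisted cleavage of the peri benzyl ether with BCl3 (CH2Cl2, −78 °C) should give (2S)-5-hydroxy-2-(2-hydroxy-4,5-dimethoxyphenyl)-7-methoxy-6,8-dimethylchroman-4-one F3. PhI(OAc)2 (1 equiv, MeCN/H2O, 0 °C) should then oxidise only the ring B para-methoxyphenol, since the ring A hydroxyl is hydrogen-bonded to C4=O and deactivated by the acyl group; the route is rejoined at 21.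

Further compounds
F1 | step 8 | (2S)-5-(benzyloxy)-7-methoxy-6,8-dimethyl-2-(2,4,5-trimethoxyphenyl)chroman-4-one | COc1cc(OC)c(cc1OC)[C@@H]1CC(=O)c2c(OCc3ccccc3)c(C)c(OC)c(C)c2O1
F2 | step 5 | racemic 5-(benzyloxy)-7-methoxy-6,8-dimethyl-2-[(trimethylsilyl)ethynyl]chroman-4-one | C[Si](C)(C)C#CC1CC(=O)c2c(OCc3ccccc3)c(C)c(OC)c(C)c2O1
F3 | step 10 | (2S)-5-hydroxy-2-(2-hydroxy-4,5-dimethoxyphenyl)-7-methoxy-6,8-dimethylchroman-4-one | COc1cc(O)c(cc1OC)[C@@H]1CC(=O)c2c(O)c(C)c(OC)c(C)c2O1
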